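Atom numbers used throughout: C1 (quaternary, angular methyl), C2, C3, C4 (isopropyl carbinol), C5 (ring-fusion CH), C6 (oxygenated carbon), C7=C8 (methyl on C8), C9, C10.

## Structural features

The target is the isovanillate (3-hydroxy-4-methoxybenzoate) of a daucane-type diol. Its core is a bicyclo[5.3.0]decene in which a cyclopentane (C1–C5) and a cycloheptene (C1, C5–C10) share the C1–C5 bond. Four stereocentres stand next to one another, C1–C5–C4 around the fusion and C6 beside C5. The fusion is cis (H5 and the C1 methyl on one face), O4 lies on the other face of the five-membered ring, syn to C6, and O6 is anti to H5. The only unsaturation of the core is the trisubstituted C7=C8 alkene, which makes the C6 ester allylic. Fragile points are this allylic ester (ionisation or transposition in acid, cleavage in base), the free phenol, and, in every C6-ketone precursor, the C4 carbinol, which is then a tertiary aldol open to retro-aldol cleavage and dehydration. The real difficulty is the congested C1/C5/C4 triad: an all-carbon quaternary centre, a fusion methine and a fully substituted carbinol, needed as one enantiomer. The feature exploited is that C1 is β to C6 through C5 while C4–C5 is an aldol bond; methyl transfer to C1 of a seven-membered C6 enone therefore creates exactly the C5 enolate that can close the cyclopentane onto a side-chain isopropyl ketone.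

## Logic of the disconnections

**24 ⇒ 23 ⇒ 18 + 21 (21 ⇐ 19).** The acyl–O6 bond is cut first, after both hydroxyls are masked as silyl ethers. It is the most fragile bond of 24 and joins two parts of very different character. The cut removes the aromatic unit as 21, one step from 19, and reduces the problem to 18. The forward demand is acylation of a hindered secondary allylic alcohol without ionising C6, followed by a desilylation that is neither acidic nor strongly basic.

**18 ⇒ 17.** The C6–H bond is removed, so the carbinol becomes the carbonyl of 17. C6 is the one stereocentre not tied to the ring fusion, and a cis-fused enone offers two clearly different faces. One stereocentre is lost and the C6 carbonyl becomes the handle for all earlier chemistry. The forward step must be a 1,2-reduction with hydride arriving on the convex face (that of H5).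

**17 ⇒ 15 ⇒ 13 (⇒ 12).** The C8–CH3 bond is cut (conjugate-addition retron in 15) and the C7=C8 unsaturation is removed (13). Because C1 is quaternary and C4 has no hydrogen, a C6 ketone can only be dehydrogenated toward C7/C8, so the position of the alkene is not in doubt. The seven-membered ring is thereby reduced to a plain ketone. The demand is two enol silane/dehydrogenation events and one 1,4-methyl transfer beside a β-oxygenated carbon. For that reason O4 is carried as a trimethylsilyl ether (13 from 12), which closes the alkoxide route to retro-aldol cleavage.

**12 ⇒ 8 + 9.** The C1–CH3 and C4–C5 bonds are cut together. C1 is the β-carbon of the C6 enone, and the C5 enolate left by methyl addition is the nucleophile of the C4–C5 aldol bond. The cyclopentane, two C–C bonds and three stereocentres disappear, leaving the achiral monocycle 8. The demand is enantioface-selective methyl transfer to a β,β-disubstituted cycloheptenone in the presence of a second ketone, followed by aldol closure through a metal-bridged array.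

**8 ⇒ 7 ⇒ 6.** The side-chain carbonyl is traced through an epoxide to a trisubstituted alkene. A free ketone would not survive the organomagnesium step that attaches the chain, whereas the alkene does. The chain becomes a commercial homoprenyl unit. The demand is epoxidation of the isolated alkene in the presence of the enone, then a hydride-shift rearrangement of the epoxide.

**6 ⇒ 2 + 3 (via 4); 2 ⇒ 1.** The C1–C2 bond is cut at a carbon that is a carbonyl carbon in the symmetric dione 1. This leaves two commercial materials. The demand is 1,2-addition to a vinylogous ester and carbonyl transposition on a seven-membered ring.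

## Other disconnections considered

**Alternative 1:** The cut goes through C1–C5 and C9–C10 and unravels both rings to the acyclic ene–vinylcyclopropane A1, in which a 1,1-disubstituted alkene (C1=C10) is tethered through C2–C4 to the vinyl terminus C5.
- Forward key step: [Rh(CO)2Cl]2 would open the cyclopropane at its less substituted C7–C9 bond and insert the alkene, giving the cis-fused bicyclo[5.3.0]dec-6-ene A2 with the angular methyl, the C8 methyl and a C4 silyl ether.
- In favour: both rings and the quaternary centre would arise in one neutral, catalytic step from a chain, and the C8 methyl arrives with the cyclopropane. On ring-forming economy and on the C8 methyl this alternative is the better plan; the chosen route buys the seven-membered ring and adds the methyl in a separate sequence.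
- Against: A2 lacks the isopropyl group and the C6 oxygen, and its alkene sits at C6=C7. The endgame would need desilylation, oxidation of C4 to the carbonyl level, isopropyl addition to a hindered, enolisable five-ring carbonyl, and an allylic oxidation with transposition. Convex-face isopropyl addition would give the right C4 epimer, but enolisation and reduction compete. In the allylic oxidation, both the site of hydrogen abstraction (H8 or H5) and the face at C6 are open questions.
- Comparison: A1 needs three stereocentres made beforehand, and C1/C5 would rest on 1,2-induction from the C4 silyl ether. In the chosen plan the O4/O6 pattern is a direct consequence of the aldol mechanism and the absolute configuration comes from a catalyst acting on an achiral substrate. The step count after the key step would be about equal. Overall the chosen plan is more predictable in stereochemistry and oxidation pattern.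

**Alternative 2:** The cut is the C1–C10 bond (retro-Cope), leading to the cis-divinylcyclopropane A3, a 1-siloxy-2-methyl-2-vinylcyclopropane attached to cyclopentene carbon C5.
- Forward key step: heating A3 would form C1–C10, break C6–C8 and close the seven-membered ring as the bis-silyl ether diene A4 (C5=C6–OSi, C8=C9), with quaternary C1.
- In favour: no reagent is needed, the siloxy donor weakens the bond that breaks, and A4 already holds the C4 carbinol, the C6 oxygen and the C8 methyl. Enol ether hydrolysis and migration of C8=C9 into conjugation would reach the oxidation pattern of 17 in one or two operations. On step economy after the key step this alternative is the better plan.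
- Against: the C1 methyl is cis to the cyclopropane across the cyclopentene double bond, so in the boat transition state it must point into the three-membered ring; with a fully substituted alkene terminus this raises the barrier. A3 has two adjacent fully substituted cyclopropane carbons that must be cis-related and matched in absolute sense to C4, because the cyclopropane configuration alone decides C1. The fusion centre C5 would be set only later, by protonation of the enol ether.
- Comparison: both plans make the quaternary centre in the ring-forming event, and on that point they are equal. The chosen plan fixes C1, C5 and C4 in one step with a geometric guarantee for the cis fusion, and its precursor 8 is reached in four steps. A3 would need a longer and stereochemically uncertain assembly.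

**Alternative 3:** The cut goes through C1–C5 and C7–C8, back to the epoxy enol silane A5. A5 has a C4–C5 epoxide, a C6=C7 enol silane and a tethered diene C1=C10–C9=C8.
- Forward key step: catalytic Et3SiOTf would open the epoxide, the diene would add at C5 with inversion and at C7, and the silyl group would end on O4. The product would be the cis-fused bicyclo[5.3.0]dec-9-en-6-one A6.
- In favour: both rings, the C4 silyl ether with its isopropyl group, the C6 ketone and the C8 methyl would appear together, and the epoxide configuration would be passed on stereospecifically. Hydrogenation of C9=C10 and dehydrogenation across C7–C8 would then reach the oxidation pattern of 17. On convergence and on step count after the key step (about five operations against seven) this alternative is the better plan. In the number of stereocentres fixed in the key step it is the equal.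
- Against: the diene terminus C1 carries both the methyl and the tether. With the tether in the E position the methyl points inward, which disfavours the s-cis geometry needed for C7–C8 closure. C1 must also bond to the congested C5 while becoming quaternary. Acyclic dienes are the less willing partners in this reaction class. The C1/C5 relationship depends on the mode of approach and is not enforced by the tether. The C9=C10 alkene is in the wrong place and the C8 stereocentre is wasted.
- Comparison: A5 needs an asymmetric epoxidation of its own plus a stereodefined diene. The chosen plan draws chirality from a catalyst in the key step, and each of its two bond formations has close precedent on cycloheptenones and on β-tethered keto-enones.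

Key step: step 5

## Remarks on the chemistry

- The sense of induction of the phosphoramidite is assumed to follow that of simple 3-alkylcyclohept-2-enones; the ligand enantiomer that delivers methyl to the Si face of C1 (priorities C5 > C2 > C10) is the one meant by L*.
- L* is O,O′-(biphenyl-2,2′-diyl) N,N-bis[1-(naphthalen-2-yl)ethyl]phosphoramidite.
- The epoxide carbon of 7 and C8 of 16 are stereochemical mixtures; both centres are destroyed in the next operation.
- Precursor 8 is used unprotected, because its second ketone is the aldol acceptor. The added safeguard is the O4 silyl ether installed directly after the key step.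

## Route

Step 1
Reactants: 1 cycloheptane-1,3-dione
Product: 2 3-(2-methylpropoxy)cyclohept-2-en-1-one
Conditions: i-BuOH, TsOH·H2O (cat.), toluene, reflux, Dean–Stark
Reagents that add atoms: 2-methylpropan-1-ol, CC(C)CO
Why: Acid-catalysed enol etherification of the 1,3-dione with azeotropic removal of water; the dione is symmetric, so only one vinylogous ester can form.

Step 2
Reactants: 2 3-(2-methylpropoxy)cyclohept-2-en-1-one; 3 5-bromo-2-methylpent-2-ene
Product: 6 3-(4-methylpent-3-en-1-yl)cyclohept-2-en-1-one, via Grignard reagent 4 (not isolated), via bromomagnesium alkoxide 5 (not isolated)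
Conditions: 3, Mg, THF, rt to 40 °C; 2, THF, 0 °C to rt; then 2 M aq. HCl, rt (40 °C if needed)
Reagents that add atoms: water, O
Why: Stork–Danheiser sequence: 1,2-addition of the homoprenyl Grignard reagent to the vinylogous ester carbonyl, then acid hydrolysis of the enol ether and loss of water transpose the carbonyl to give the 3-alkyl enone. On a seven-membered ring the dehydration is slower than on a six-membered one, so the acid stage is run to completion.

Step 3
Reactants: 6 3-(4-methylpent-3-en-1-yl)cyclohept-2-en-1-one
Product: 7 3-[2-(3,3-dimethyloxiran-2-yl)ethyl]cyclohept-2-en-1-one (racemic)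
Conditions: mCPBA (1.05 equiv), NaHCO3, CH2Cl2, 0 °C
Reagents that add atoms: 3-chloroperoxybenzoic acid, OOC(=O)c1cccc(Cl)c1
Why: Prilezhaev epoxidation; the electron-rich trisubstituted alkene reacts far faster with the electrophilic peracid than the electron-poor enone alkene, and the buffer protects the epoxide. The new centre is racemic and disappears in step 4.

Step 4
Reactants: 7 3-[2-(3,3-dimethyloxiran-2-yl)ethyl]cyclohept-2-en-1-one
Product: 8 3-(4-methyl-3-oxopentyl)cyclohept-2-en-1-one
Conditions: BF3·OEt2 (0.3 equiv), CH2Cl2, −78 to −20 °C
Reagents that add atoms: none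
Why: Meinwald rearrangement: the Lewis acid opens the epoxide at the tertiary carbon and a 1,2-hydride shift from the neighbouring CH (hydride migrating in preference to the primary alkyl group) gives the isopropyl ketone. The enone is a poor nucleophile and should not intercept the cation.

Step 5
Reactants: 8 3-(4-methyl-3-oxopentyl)cyclohept-2-en-1-one; 9 trimethylaluminium
Product: 12 (3R,3aR,8aR)-3-hydroxy-8a-methyl-3-(propan-2-yl)octahydroazulen-4(1H)-one, via dimethylaluminium enolate 10 (not isolated), via aluminium aldolate 11 (not isolated)
Conditions: CuTC (copper thiophene-2-carboxylate, Cu(O2CC4H3S), 5 mol %), L* (10 mol %), Me3Al (2.2 equiv), Et2O, −30 °C, then 0 °C; aq. KNaC4H4O6 (potassium sodium tartrate)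
Reagents that add atoms: trimethylaluminium (9), C[Al](C)C
Why: Methyl passes from Me3Al to the ligated monovalent copper centre, which binds the aluminium-activated enone; oxidative addition at C1 (a trivalent copper intermediate) and reductive elimination form C1–CH3 and leave the dimethylaluminium enolate 10 with a fixed C5=C6 double bond. The closest known reaction types are the copper–phosphoramidite-catalysed conjugate addition of trialkylaluminium reagents to 3-substituted cyclohex- and cyclohept-2-enones, which builds quaternary centres, and the copper-catalysed tandem conjugate addition–aldol cyclisation of enones that carry a ketone on the β side chain. The cyclopentane closes by a 5-(enolexo)-exo-trig aldol addition of C5 to the C4 carbonyl through a six-membered array in which aluminium bridges O6 and O4 (10 to 11). C1 is set by the ligand, which directs methyl to the Si face and gives (R)-C1. C5 is set by the tether: the three-atom chain on C1 can reach C5 only on its own face, so the fusion must be cis. C4 is set by the bridged transition state, which holds O4 on the side of C6 and turns the isopropyl group to the convex, H5 side. The step needs 1,4- over 1,2-addition at two carbonyls and an enolate that does not migrate: copper catalysis in ether at −30 °C should outrun uncatalysed addition of Me3Al, the α-branched side-chain ketone is hindered, and in the aprotic medium the enolate cannot equilibrate toward C7 before it is consumed. The chelated aldolate 11 resists retro-aldol cleavage and releases 12 only on tartrate work-up.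

Step 6
Reactants: 12 (3R,3aR,8aR)-3-hydroxy-8a-methyl-3-(propan-2-yl)octahydroazulen-4(1H)-one
Product: 13 (3R,3aR,8aR)-8a-methyl-3-(propan-2-yl)-3-[(trimethylsilyl)oxy]octahydroazulen-4(1H)-one
Conditions: 1-(trimethylsilyl)imidazole, CH2Cl2, rt
Reagents that add atoms: 1-(trimethylsilyl)-1H-imidazole, C[Si](C)(C)n1ccnc1
Why: Silylation of the hindered tertiary alcohol by a powerful, non-acidic silyl donor that does not enolise the ketone. The ether removes the alkoxide pathway to retro-aldol cleavage and dehydration in the enolate and cuprate steps that follow.

Step 7
Reactants: 13 (3R,3aR,8aR)-8a-methyl-3-(propan-2-yl)-3-[(trimethylsilyl)oxy]octahydroazulen-4(1H)-one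
Product: 15 (3R,3aR,8aR)-8a-methyl-3-(propan-2-yl)-3-[(trimethylsilyl)oxy]-2,3,3a,7,8,8a-hexahydroazulen-4(1H)-one, via trimethylsilyl enol ether 14 (not isolated)
Conditions: LiN(iPr)2 (LDA, 1.3 equiv), Me3SiCl, THF, −78 °C; crude enol silane (salts filtered off, solvent exchanged), Pd(OAc)2 (1.05 equiv), MeCN, rt
Reagents that add atoms: none
Why: Kinetic deprotonation at the unhindered C7 methylene (C5–H lies between two fully substituted carbons) and O-silylation, then Ito–Saegusa oxidation. The divalent palladium enolate can undergo β-hydride elimination only with C8–H, so the C7=C8 enone is the sole possible product.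

Step 8
Reactants: 15 (3R,3aR,8aR)-8a-methyl-3-(propan-2-yl)-3-[(trimethylsilyl)oxy]-2,3,3a,7,8,8a-hexahydroazulen-4(1H)-one
Product: 17 (3R,3aR,8aR)-6,8a-dimethyl-3-(propan-2-yl)-3-[(trimethylsilyl)oxy]-2,3,3a,7,8,8a-hexahydroazulen-4(1H)-one, via C8-methyl enol silane 16 (not isolated)
Conditions: Me2CuLi (from MeLi and CuI, 1.5 equiv), Me3SiCl, THF–Et2O, −78 °C; crude enol silane, Pd(OAc)2 (1.05 equiv), MeCN, rt
Reagents that add atoms: lithium dimethylcuprate, [Li+].C[Cu-]C
Why: Silyl chloride-accelerated Gilman conjugate addition places the methyl on C8 and delivers the C6=C7 enol silane regiospecifically. A second Ito–Saegusa oxidation removes the C8 hydrogen, which erases the transient C8 stereocentre and gives the β-methyl enone.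

Step 9
Reactants: 17 (3R,3aR,8aR)-6,8a-dimethyl-3-(propan-2-yl)-3-[(trimethylsilyl)oxy]-2,3,3a,7,8,8a-hexahydroazulen-4(1H)-one
Product: 18 (3R,3aS,4R,8aR)-6,8a-dimethyl-3-(propan-2-yl)-3-[(trimethylsilyl)oxy]-1,2,3,3a,4,7,8,8a-octahydroazulen-4-ol
Conditions: NaBH4, CeCl3·7H2O, MeOH, −78 °C
Reagents that add atoms: none
Why: Luche reduction secures 1,2-selectivity. Hydride should reach the Si face of C6, the convex face carrying H5, anti to the C4 substituent on the α-carbon whose silyloxy group leans over the carbonyl; this sets (R)-C6 with O6 anti to H5.

Step 10
Reactants: 19 3-hydroxy-4-methoxybenzoic acid (isovanillic acid)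
Product: 21 3-[(tert-butyldimethylsilyl)oxy]-4-methoxybenzoic acid, via bis-silylated acid 20 (not isolated)
Conditions: t-BuMe2SiCl (2.3 equiv), imidazole, DMF, rt; then AcOH, THF, H2O, rt
Reagents that add atoms: tert-butyldimethylsilyl chloride, CC(C)(C)[Si](C)(C)Cl
Why: Exhaustive silylation followed by selective hydrolysis of the much more labile silyl ester under mild aqueous acid, which leaves the aryl silyl ether in place.

Step 11
Reactants: 18 (3R,3aS,4R,8aR)-6,8a-dimethyl-3-(propan-2-yl)-3-[(trimethylsilyl)oxy]-1,2,3,3a,4,7,8,8a-octahydroazulen-4-ol; 21 3-[(tert-butyldimethylsilyl)oxy]-4-methoxybenzoic acid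
Product: 23 (3R,3aS,4R,8aR)-6,8a-dimethyl-3-(propan-2-yl)-3-[(trimethylsilyl)oxy]-1,2,3,3a,4,7,8,8a-octahydroazulen-4-yl 3-[(tert-butyldimethylsilyl)oxy]-4-methoxybenzoate, via mixed anhydride 22 (not isolated)
Conditions: 21, 2,4,6-trichlorobenzoyl chloride, Et3N, THF, rt; then 18, DMAP, toluene, rt to 60 °C
Reagents that add atoms: none
Why: Yamaguchi esterification: DMAP attacks the mixed anhydride at the less hindered aroyl carbonyl and the acylpyridinium ion acylates the hindered allylic alcohol with retention at C6. No acid or strong base touches the allylic system.

Step 12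
Reactants: 23 (3R,3aS,4R,8aR)-6,8a-dimethyl-3-(propan-2-yl)-3-[(trimethylsilyl)oxy]-1,2,3,3a,4,7,8,8a-octahydroazulen-4-yl 3-[(tert-butyldimethylsilyl)oxy]-4-methoxybenzoate
Product: 24 (3R,3aS,4R,8aR)-3-hydroxy-6,8a-dimethyl-3-(propan-2-yl)-1,2,3,3a,4,7,8,8a-octahydroazulen-4-yl 3-hydroxy-4-methoxybenzoate
Conditions: Bu4NF (TBAF, 2.5 equiv), AcOH (2.5 equiv), THF, 0 °C to rt
Reagents that add atoms: none
Why: Fluoride cleaves the aryl silyl ether and the tertiary trimethylsilyl ether in one operation. Acetic acid buffers the phenoxide and alkoxide, so the allylic aryl ester should be neither hydrolysed nor transposed.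

## Compound list

1 | cycloheptane-1,3-dione | O=C1CCCCC(=O)C1 | starting material
2 | 3-(2-methylpropoxy)cyclohept-2-en-1-one | CC(C)COC1=CC(=O)CCCC1 | intermediate
3 | 5-bromo-2-methylpent-2-ene | CC(C)=CCCBr | starting material
4 | (4-methylpent-3-en-1-yl)magnesium bromide | CC(C)=CCC[Mg]Br | intermediate (not isolated)
5 | bromomagnesium 1-(4-methylpent-3-en-1-yl)-3-(2-methylpropoxy)cyclohept-2-en-1-olate (racemic) | CC(C)COC1=CC(CCC=C(C)C)(O[Mg]Br)CCCC1 | intermediate (not isolated)
6 | 3-(4-methylpent-3-en-1-yl)cyclohept-2-en-1-one | CC(C)=CCCC1=CC(=O)CCCC1 | intermediate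
7 | 3-[2-(3,3-dimethyloxiran-2-yl)ethyl]cyclohept-2-en-1-one (racemic) | CC1(C)OC1CCC1=CC(=O)CCCC1 | intermediate
8 | 3-(4-methyl-3-oxopentyl)cyclohept-2-en-1-one | CC(C)C(=O)CCC1=CC(=O)CCCC1 | intermediate
9 | trimethylaluminium | C[Al](C)C | starting material
10 | dimethylaluminium (3R)-3-methyl-3-(4-methyl-3-oxopentyl)cyclohept-1-en-1-olate | CC(C)C(=O)CC[C@]1(C)C=C(O[Al](C)C)CCCC1 | intermediate (not isolated)
11 | O4-dimethylaluminium aldolate of 12, chelated to O6 | O=C1CCCC[C@]2(C)CC[C@@](O[Al](C)C)(C(C)C)[C@H]12 | intermediate (not isolated)
12 | (3R,3aR,8aR)-3-hydroxy-8a-methyl-3-(propan-2-yl)octahydroazulen-4(1H)-one (cis-fused; OH syn to the C6 carbonyl) | O=C1CCCC[C@]2(C)CC[C@@](O)(C(C)C)[C@H]12 | intermediate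
13 | (3R,3aR,8aR)-8a-methyl-3-(propan-2-yl)-3-[(trimethylsilyl)oxy]octahydroazulen-4(1H)-one | O=C1CCCC[C@]2(C)CC[C@@](O[Si](C)(C)C)(C(C)C)[C@H]12 | intermediate
14 | C6 trimethylsilyl enol ether of 13 (C6=C7; C1, C4, C5 as in 13) | C[Si](C)(C)OC1=CCCC[C@]2(C)CC[C@@](O[Si](C)(C)C)(C(C)C)[C@H]12 | intermediate (not isolated)
15 | (3R,3aR,8aR)-8a-methyl-3-(propan-2-yl)-3-[(trimethylsilyl)oxy]-2,3,3a,7,8,8a-hexahydroazulen-4(1H)-one | O=C1C=CCC[C@]2(C)CC[C@@](O[Si](C)(C)C)(C(C)C)[C@H]12 | intermediate
16 | C6 trimethylsilyl enol ether (C6=C7) bearing the new C8 methyl, C8 epimers; C1, C4, C5 as in 13 | C[Si](C)(C)OC1=CC(C)CC[C@]2(C)CC[C@@](O[Si](C)(C)C)(C(C)C)[C@H]12 | intermediate (not isolated)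
17 | (3R,3aR,8aR)-6,8a-dimethyl-3-(propan-2-yl)-3-[(trimethylsilyl)oxy]-2,3,3a,7,8,8a-hexahydroazulen-4(1H)-one | O=C1C=C(C)CC[C@]2(C)CC[C@@](O[Si](C)(C)C)(C(C)C)[C@H]12 | intermediate
18 | (3R,3aS,4R,8aR)-6,8a-dimethyl-3-(propan-2-yl)-3-[(trimethylsilyl)oxy]-1,2,3,3a,4,7,8,8a-octahydroazulen-4-ol | O[C@@H]1C=C(C)CC[C@]2(C)CC[C@@](O[Si](C)(C)C)(C(C)C)[C@H]12 | intermediate
19 | 3-hydroxy-4-methoxybenzoic acid (isovanillic acid) | COc1ccc(C(=O)O)cc1O | starting material
20 | tert-butyldimethylsilyl 3-[(tert-butyldimethylsilyl)oxy]-4-methoxybenzoate | COc1ccc(C(=O)O[Si](C)(C)C(C)(C)C)cc1O[Si](C)(C)C(C)(C)C | intermediate (not isolated)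
21 | 3-[(tert-butyldimethylsilyl)oxy]-4-methoxybenzoic acid | COc1ccc(C(=O)O)cc1O[Si](C)(C)C(C)(C)C | intermediate
22 | 3-[(tert-butyldimethylsilyl)oxy]-4-methoxybenzoic 2,4,6-trichlorobenzoic anhydride | COc1ccc(C(=O)OC(=O)c2c(Cl)cc(Cl)cc2Cl)cc1O[Si](C)(C)C(C)(C)C | intermediate (not isolated)
23 | (3R,3aS,4R,8aR)-6,8a-dimethyl-3-(propan-2-yl)-3-[(trimethylsilyl)oxy]-1,2,3,3a,4,7,8,8a-octahydroazulen-4-yl 3-[(tert-butyldimethylsilyl)oxy]-4-methoxybenzoate | COc1ccc(C(=O)O[C@@H]2C=C(C)CC[C@]3(C)CC[C@@](O[Si](C)(C)C)(C(C)C)[C@H]23)cc1O[Si](C)(C)C(C)(C)C | intermediate
24 | (3R,3aS,4R,8aR)-3-hydroxy-6,8a-dimethyl-3-(propan-2-yl)-1,2,3,3a,4,7,8,8a-octahydroazulen-4-yl 3-hydroxy-4-methoxybenzoate | COc1ccc(C(=O)O[C@@H]2C=C(C)CC[C@]3(C)CC[C@@](O)(C(C)C)[C@H]23)cc1O | target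

## Step count and least certain steps

Total: 12 steps. Longest linear sequence: 11 steps (steps 1–9, 11 and 12, from 1); step 10 is a one-step branch from 19.

**Step 5 (key step).** The most likely failure is loss of control in the second half of the tandem: the aluminium enolate may add to the ketone through an open arrangement activated by a second Me3Al, eroding selectivity at C4, or ring closure may lag and allow direct methyl addition to a carbonyl. Enantioselectivity could also suffer if the Lewis-basic side-chain ketone competes for the catalyst.
Fallback: the two events are separated. Setting out from 8, the same copper-catalysed methyl addition is run and the enolate is intercepted at −30 °C with Me3SiOTf as the regiodefined enol silane (3R)-trimethyl{[3-methyl-3-(4-methyl-3-oxopentyl)cyclohept-1-en-1-yl]oxy}silane F1. F1 is then cyclised in a separate intramolecular Mukaiyama aldol reaction (TiCl4, CH2Cl2, −78 °C). The tether again enforces cis fusion and the isopropyl group should take the convex side. Aqueous work-up rejoins the route at 12.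

**Step 4.** After Lewis-acid opening the cation may take other paths than hydride shift: alkyl migration to an aldehyde, proton loss to an allylic alcohol, or capture of fluoride. The ratio depends on the Lewis acid and cannot be guaranteed.
Fallback: setting out from 7, oxidative cleavage of the epoxide with H5IO6 (Et2O–THF, 0 °C) gives 3-(3-oxocyclohept-1-en-1-yl)propanal F2. Addition of i-PrMgCl/CeCl3 at −78 °C, selective for the aldehyde over the β,β-disubstituted enone, gives 3-(3-hydroxy-4-methylpentyl)cyclohept-2-en-1-one F3. Dess–Martin oxidation of F3 rejoins the route at 8.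

**Step 9.** Facial selectivity may be poor. The angular C1 methyl stands on the convex face, 1,3 to C6, while the C4 substituents shield the other face, so the difference between the faces may be modest in a flexible seven-membered ring.
Fallback: setting out from 17, the concave-face product (3R,3aS,4S,8aR)-6,8a-dimethyl-3-(propan-2-yl)-3-[(trimethylsilyl)oxy]-1,2,3,3a,4,7,8,8a-octahydroazulen-4-ol F4 is separated and not discarded. F4 is esterified with 21 under Mitsunobu conditions (PPh3, diisopropyl azodicarboxylate, toluene, 0 °C to rt), so the C6–O bond is made with inversion by the carboxylate. This rejoins the route at 23.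

**Step 7.** The palladium stage may stall through protodesilylation back to the ketone before β-hydride elimination, or enolisation may be incompletely regioselective, which lowers conversion.
Fallback: setting out from 13, the lithium enolate (LiN(iPr)2, THF, −78 °C) is quenched with PhSeBr to give the C7 selenide (3R,3aR,8aR)-8a-methyl-5-(phenylselanyl)-3-(propan-2-yl)-3-[(trimethylsilyl)oxy]octahydroazulen-4(1H)-one F5. Oxidation (H2O2, pyridine, CH2Cl2, 0 °C) and selenoxide syn-elimination toward C8–H rejoin the route at 15.

**Step 2.** On a seven-membered ring the hydrolysis may stop before dehydration of the β-hydroxy ketone stage is complete, and forcing the acid may hydrate the side-chain alkene.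
Fallback: setting out from 1, triflation (Tf2O, pyridine, CH2Cl2, −78 °C) gives 3-oxocyclohept-1-en-1-yl trifluoromethanesulfonate F6. Cross-coupling of F6 with Grignard reagent 4 under Fe(acac)3 catalysis (iron tris(acetylacetonate), THF/NMP, −30 °C) forms the C1–C2 bond without any hydrolysis step and rejoins the route at 6.

## Further compounds

F1 | step 5 | (3R)-trimethyl{[3-methyl-3-(4-methyl-3-oxopentyl)cyclohept-1-en-1-yl]oxy}silane | CC(C)C(=O)CC[C@]1(C)C=C(O[Si](C)(C)C)CCCC1
F2 | step 4 | 3-(3-oxocyclohept-1-en-1-yl)propanal | O=CCCC1=CC(=O)CCCC1
F3 | step 4 | 3-(3-hydroxy-4-methylpentyl)cyclohept-2-en-1-one (racemic) | CC(C)C(O)CCC1=CC(=O)CCCC1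
F4 | step 9 | (3R,3aS,4S,8aR)-6,8a-dimethyl-3-(propan-2-yl)-3-[(trimethylsilyl)oxy]-1,2,3,3a,4,7,8,8a-octahydroazulen-4-ol | O[C@H]1C=C(C)CC[C@]2(C)CC[C@@](O[Si](C)(C)C)(C(C)C)[C@H]12
F5 | step 7 | (3R,3aR,8aR)-8a-methyl-5-(phenylselanyl)-3-(propan-2-yl)-3-[(trimethylsilyl)oxy]octahydroazulen-4(1H)-one (C7 epimers) | O=C1C([Se]c3ccccc3)CCC[C@]2(C)CC[C@@](O[Si](C)(C)C)(C(C)C)[C@H]12
F6 | step 2 | 3-oxocyclohept-1-en-1-yl trifluoromethanesulfonate | O=C1C=C(OS(=O)(=O)C(F)(F)F)CCCC1
A1 | alternative 1 | tert-butyldimethylsilyl ether of (E)-6-methyl-1-(trans-2-methylcyclopropyl)hepta-1,6-dien-3-ol, single enantiomer as in the SMILES | C=C(C)CC[C@@H](O[Si](C)(C)C(C)(C)C)/C=C/[C@@H]1C[C@H]1C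
A2 | alternative 1 | cis-fused 3-[(tert-butyldimethylsilyl)oxy]-6,8a-dimethyl-1,2,3,3a,6,7,8,8a-octahydroazulene (C6=C7; C1 and C5 as in 24) | C1=C[C@H](C)CC[C@]2(C)CC[C@@H](O[Si](C)(C)C(C)(C)C)[C@H]12
A3 | alternative 2 | triethyl{[2-ethenyl-2-methyl-1-[2-methyl-5-(propan-2-yl)-5-[(trimethylsilyl)oxy]cyclopent-1-en-1-yl]cyclopropyl]oxy}silane, vinyl and cyclopentenyl cis, C4 as in 24 | C=C[C@]1(C)C[C@]1(O[Si](CC)(CC)CC)C1=C(C)CC[C@@]1(O[Si](C)(C)C)C(C)C
A4 | alternative 2 | 6,8a-dimethyl-3-(propan-2-yl)-4-[(triethylsilyl)oxy]-3-[(trimethylsilyl)oxy]-1,2,3,5,8,8a-hexahydroazulene (C5=C6, C8=C9; C1 and C4 as in 24) | CC1=CC[C@]2(C)CC[C@@](O[Si](C)(C)C)(C(C)C)C2=C(O[Si](CC)(CC)CC)C1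
A5 | alternative 3 | triethyl({1-[3-[(3E,5E)-3-methylhepta-3,5-dien-1-yl]-3-(propan-2-yl)oxiran-2-yl]ethenyl}oxy)silane, enol-silane carbon and dienyl chain cis on the oxirane | C=C(O[Si](CC)(CC)CC)[C@H]1O[C@@]1(C(C)C)CC/C(C)=C/C=C/C
A6 | alternative 3 | cis-fused 6,8a-dimethyl-3-(propan-2-yl)-3-[(triethylsilyl)oxy]-2,3,3a,5,6,8a-hexahydroazulen-4(1H)-one (C9=C10; C1, C4, C5 as in 24) | O=C1C[C@H](C)C=C[C@]2(C)CC[C@@](O[Si](CC)(CC)CC)(C(C)C)[C@H]12
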